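**Plan**
- Retrosynthesis: the three phenols are unmasked last (methyl at O5 and O5'', benzyl at O4''') and the C4/C4'' ketones are taken back to carbinols. The strategic cut is then O1–C8a and O1''–C8a'', which opens rings C and C'' to a dibromo tetraol.
- The tetraol goes back to a bis(1,3-diketone) (four C=O reductions). This is cut at C3–C4 and C3''–C4'' (aldols), at C4''–C4a'' (formyl group) and at the diaryl ether C4'–O–C6''.
- Forward: SNAr diaryl ether, formylation, aldol/oxidation to the first diketone, aldol/oxidation to the second, fourfold transfer hydrogenation. Rings C and C'' then close together in one double aryl etherification; oxidation at C4/C4'' and deprotection finish the route.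
- Enabling feature: O1–C8a and O1''–C8a'' are aryl–oxygen bonds of rings C and C'' lying ortho to the chains that end at C4 and C4''. With C4 and C4'' held as sp3 carbinols, C2 and C2'' are ordinary benzylic alcohols that cannot open to a chalcone.
- Stereochemistry: C2 and C2'' (both S) are set by (S,S)-TsDPEN–ruthenium transfer hydrogenation and are retained because the ring closure never breaks the C2–O or C2''–O bonds. C4 and C4'' are transient centres.

Key step: step 8

Remark: the four starting materials are taken as commercial. The carbinol centres at C4 and C4'' are drawn S, as the catalyst rule predicts (anti diols, 2,4-cis flavan-4-ols), but either configuration there would serve, since both carbons become carbonyl carbons in step 9.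

**Route**

Step 1
Reactants: 1 4-bromo-2,6-dimethoxyphenol; 2 4'-fluoroacetophenone
Product: 3 1-[4-(4-bromo-2,6-dimethoxyphenoxy)phenyl]ethan-1-one
Conditions: K2CO3, DMSO, 120 °C
Reagents that add atoms: none
Why: Nucleophilic aromatic substitution (addition–elimination through a Meisenheimer adduct) in which the phenoxide of 1 displaces the fluoride activated by the para acetyl group, while the bromide on the electron-rich ring is no SNAr leaving group.

Step 2
Reactants: 3 1-[4-(4-bromo-2,6-dimethoxyphenoxy)phenyl]ethan-1-one
Product: 5 3-(4-acetylphenoxy)-6-bromo-2,4-dimethoxybenzaldehyde, via α-chloro ether 4 (not isolated)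
Conditions: Cl2CHOMe, TiCl4, CH2Cl2, 0 °C to rt; then H2O
Reagents that add atoms: dichloromethyl methyl ether, COC(Cl)Cl; water, O
Why: Rieche formylation, in which the methoxychlorocarbenium ion attacks the only open position type of the trioxygenated ring (C3 ≡ C5, ortho and para to the methoxy groups), the acetylated ring being deactivated, and water hydrolyses the α-chloro ether to the aldehyde.

Step 3
Reactants: 5 3-(4-acetylphenoxy)-6-bromo-2,4-dimethoxybenzaldehyde; 6 4'-(benzyloxy)acetophenone
Product: 8 racemic 3-[3-(4-acetylphenoxy)-6-bromo-2,4-dimethoxyphenyl]-1-[4-(benzyloxy)phenyl]-3-hydroxypropan-1-one, via lithium enolate 7 (not isolated)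
Conditions: 6 (1.1 equiv), LDA (1.05 equiv), THF, −78 °C; then 5, −78 °C; AcOH quench at −78 °C
Reagents that add atoms: none
Why: Directed crossed aldol addition in which the preformed lithium enolate adds to the aldehyde of 5 at −78 °C much faster than it adds to or deprotonates the aryl methyl ketone; the new carbinol (C4'') is formed racemic on purpose because step 4 erases it.

Step 4
Reactants: 8 racemic β-hydroxy ketone
Product: 9 1-[3-(4-acetylphenoxy)-6-bromo-2,4-dimethoxyphenyl]-3-[4-(benzyloxy)phenyl]propane-1,3-dione
Conditions: IBX, EtOAc, 77 °C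
Reagents that add atoms: none
Why: IBX oxidation of a β-hydroxy ketone to the 1,3-diketone, a reaction known to stop at the enolized diketone and to leave the methyl ketone, the aryl bromide and the benzyl ether alone.

Step 5
Reactants: 9 1,3-diketone bearing the acetyl group; 10 2-bromo-4,6-dimethoxybenzaldehyde
Product: 12 racemic 1-[4-(benzyloxy)phenyl]-3-[6-bromo-3-{4-[3-(2-bromo-4,6-dimethoxyphenyl)-3-hydroxypropanoyl]phenoxy}-2,4-dimethoxyphenyl]propane-1,3-dione, via dilithium bis-enolate 11 (not isolated)
Conditions: LDA (2.2 equiv), THF, −78 °C; then 10, −78 °C; AcOH quench at −78 °C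
Reagents that add atoms: none
Why: Directed aldol addition with internal protection, in which the first equivalent of LDA turns the 1,3-diketone into its chelated, unreactive enolate, the second enolizes the acetyl group, and only this more basic enolate adds to the hindered aldehyde; the carbinol formed (C4) is racemic and is erased in step 6.

Step 6
Reactants: 12 racemic hydroxy triketone
Product: 13 1-[4-(benzyloxy)phenyl]-3-[6-bromo-3-{4-[3-(2-bromo-4,6-dimethoxyphenyl)-3-oxopropanoyl]phenoxy}-2,4-dimethoxyphenyl]propane-1,3-dione (bis-1,3-diketone)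
Conditions: IBX, EtOAc, 77 °C
Reagents that add atoms: none
Why: The same IBX oxidation of a β-hydroxy ketone as in step 4, giving the second enolized 1,3-diketone without touching the first.

Step 7
Reactants: 13 bis(1,3-diketone)
Product: 15 anti,anti-tetraol dibromide (all four carbinols S), via bis(β-hydroxy ketone) 14 (not isolated)
Conditions: RuCl[(S,S)-TsDPEN](p-cymene) (10 mol %), HCO2H/Et3N (5:2), CH2Cl2, 30 °C
Reagents that add atoms: none
Why: Noyori–Ikariya asymmetric transfer hydrogenation of 1,3-diaryl-1,3-diketones to anti-1,3-diols, in which the (S,S)-TsDPEN ruthenium hydride attacks the same enantioface of every aryl ketone, so that C2 and C2'' (and by the same rule C4 and C4'') are set S under catalyst control, the unhindered carbonyls reacting first and the second reduction in each half being again catalyst-controlled and therefore anti.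

Step 8
Reactants: 15 anti,anti-tetraol dibromide
Product: 18 (2S,4S,2''S,4''S)-bis(flavan-4-ol), via ring-C monocyclized bromo diol 16 (not isolated), via ring-C'' monocyclized bromo diol 17 (not isolated)
Conditions: Pd(OAc)2 (10 mol %), rac-2-(di-tert-butylphosphino)-1,1'-binaphthyl (12 mol %), Cs2CO3, toluene, 70 °C
Reagents that add atoms: none
Why: Zerovalent palladium, formed in situ from Pd(OAc)2 and the bulky electron-rich phosphine, inserts into the C8a–Br and C8a''–Br bonds to give arylpalladium bromides (divalent palladium); carbonate-assisted deprotonation brings the C2 (C2'') alkoxide onto the metal, and C–O reductive elimination releases the chroman. The closest known reaction type is the Buchwald intramolecular etherification of aryl bromides carrying a tethered secondary alcohol, which gives chromans, 2-arylchromans included, without loss of optical purity. Ring C and ring C'' each close in a six-membered exo-type mode by reductive elimination from a seven-membered aryl(alkoxo)palladium chelate, O1 (O1'') being delivered to C8a (C8a''); the two closures are independent, so either monocyclized bromo diol simply reacts on. No stereocentre is created: the C2–O and C2''–O bonds are never broken, so the S configuration from step 7 is retained, and with sp3 carbinols at C4 and C4'' there is no retro-oxa-Michael opening under the hot basic conditions. The step needs selection between the two hydroxyls of each 1,3-diol and reductive elimination ahead of β-hydride elimination. The first is secured by ring size, because the C4 (C4'') alkoxide can only form a five-membered palladacycle that would have to eliminate to a benzoxete and whose C4–H cannot lie syn-coplanar with the Pd–O bond; the second is secured by the bulky ligand, the weak base and the moderate temperature.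

Step 9
Reactants: 18 (2S,4S,2''S,4''S)-bis(flavan-4-ol)
Product: 19 (2S,2''S)-4'''-O-benzyl-5,7,5'',7''-tetra-O-methyl bis-flavanone
Conditions: Dess–Martin periodinane, pyridine, CH2Cl2, 0 °C to rt
Reagents that add atoms: none
Why: Dess–Martin oxidation of the two secondary benzylic carbinols to ketones, with pyridine buffering so that the acid-labile 5,7-dimethoxyflavan-4-ols do not ionize, and with no reagent present that could open ring C or touch C2 and C2''.

Step 10
Reactants: 19 protected bis-flavanone
Product: 21 7,7''-di-O-methyltetrahydrohinokiflavone, via tris(dichloroboryl) ether 20 (not isolated)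
Conditions: BCl3, C6HMe5, CH2Cl2, −78 to 0 °C; then H2O
Reagents that add atoms: none
Why: Chelation-controlled ether cleavage in which BCl3 bound to each C4 carbonyl removes only the peri methyl groups at O5 and O5'' (the O7 and O7'' methyl ethers have no chelating neighbour), the same reagent cleaves the benzyl ether with pentamethylbenzene trapping the benzyl cation, and the low temperature keeps ring C closed so that C2 and C2'' stay S.

**Compound list**
1 | 4-bromo-2,6-dimethoxyphenol | COc1cc(Br)cc(OC)c1O | starting material
2 | 4'-fluoroacetophenone | CC(=O)c1ccc(F)cc1 | starting material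
3 | 1-[4-(4-bromo-2,6-dimethoxyphenoxy)phenyl]ethan-1-one | CC(=O)c1ccc(Oc2c(OC)cc(Br)cc2OC)cc1 | intermediate
4 | 1-{4-[4-bromo-3-(chloro(methoxy)methyl)-2,6-dimethoxyphenoxy]phenyl}ethan-1-one (α-chloro ether, not isolated) | CC(=O)c1ccc(Oc2c(OC)cc(Br)c(C(Cl)OC)c2OC)cc1 | intermediate
5 | 3-(4-acetylphenoxy)-6-bromo-2,4-dimethoxybenzaldehyde | CC(=O)c1ccc(Oc2c(OC)cc(Br)c(C=O)c2OC)cc1 | intermediate
6 | 4'-(benzyloxy)acetophenone | CC(=O)c1ccc(OCc2ccccc2)cc1 | starting material
7 | lithium 1-[4-(benzyloxy)phenyl]ethenolate (not isolated) | [Li]OC(=C)c1ccc(OCc2ccccc2)cc1 | intermediate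
8 | racemic 3-[3-(4-acetylphenoxy)-6-bromo-2,4-dimethoxyphenyl]-1-[4-(benzyloxy)phenyl]-3-hydroxypropan-1-one | CC(=O)c1ccc(Oc2c(OC)cc(Br)c(C(O)CC(=O)c3ccc(OCc4ccccc4)cc3)c2OC)cc1 | intermediate
9 | 1-[3-(4-acetylphenoxy)-6-bromo-2,4-dimethoxyphenyl]-3-[4-(benzyloxy)phenyl]propane-1,3-dione (drawn as diketo form) | CC(=O)c1ccc(Oc2c(OC)cc(Br)c(C(=O)CC(=O)c3ccc(OCc4ccccc4)cc3)c2OC)cc1 | intermediate
10 | 2-bromo-4,6-dimethoxybenzaldehyde | COc1cc(Br)c(C=O)c(OC)c1 | starting material
11 | dilithium bis-enolate of 9 (diketonate plus acetyl enolate, not isolated) | [Li]OC(=C)c1ccc(Oc2c(OC)cc(Br)c(C(=O)C=C(O[Li])c3ccc(OCc4ccccc4)cc3)c2OC)cc1 | intermediate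
12 | racemic 1-[4-(benzyloxy)phenyl]-3-[6-bromo-3-{4-[3-(2-bromo-4,6-dimethoxyphenyl)-3-hydroxypropanoyl]phenoxy}-2,4-dimethoxyphenyl]propane-1,3-dione | COc1cc(OC)c(C(O)CC(=O)c2ccc(Oc3c(OC)cc(Br)c(C(=O)CC(=O)c4ccc(OCc5ccccc5)cc4)c3OC)cc2)c(Br)c1 | intermediate
13 | 1-[4-(benzyloxy)phenyl]-3-[6-bromo-3-{4-[3-(2-bromo-4,6-dimethoxyphenyl)-3-oxopropanoyl]phenoxy}-2,4-dimethoxyphenyl]propane-1,3-dione (bis-1,3-diketone) | COc1cc(OC)c(C(=O)CC(=O)c2ccc(Oc3c(OC)cc(Br)c(C(=O)CC(=O)c4ccc(OCc5ccccc5)cc4)c3OC)cc2)c(Br)c1 | intermediate
14 | bis(β-hydroxy ketone), S carbinols at C2 and C2'', ketones at C4 and C4'' (not isolated) | COc1cc(OC)c(C(=O)C[C@H](O)c2ccc(Oc3c(OC)cc(Br)c(C(=O)C[C@H](O)c4ccc(OCc5ccccc5)cc4)c3OC)cc2)c(Br)c1 | intermediate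
15 | (1S,3S)-1-(2-bromo-4,6-dimethoxyphenyl)-3-[4-(4-bromo-3-{(1S,3S)-3-[4-(benzyloxy)phenyl]-1,3-dihydroxypropyl}-2,6-dimethoxyphenoxy)phenyl]propane-1,3-diol (anti,anti-tetraol dibromide) | COc1cc(OC)c([C@@H](O)C[C@H](O)c2ccc(Oc3c(OC)cc(Br)c([C@@H](O)C[C@H](O)c4ccc(OCc5ccccc5)cc4)c3OC)cc2)c(Br)c1 | intermediate
16 | monocyclized bromo diol with ring C closed, (2S,4S)-flavan-4-ol carrying the open (S,S)-bromo diol of the second unit (not isolated) | COc1cc(OC)c2c(c1)O[C@H](c1ccc(Oc3c(OC)cc(Br)c([C@@H](O)C[C@H](O)c4ccc(OCc5ccccc5)cc4)c3OC)cc1)C[C@@H]2O | intermediate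
17 | monocyclized bromo diol with ring C'' closed, (2''S,4''S)-flavan-4-ol carrying the open (S,S)-bromo diol of the first unit (not isolated) | COc1cc(OC)c([C@@H](O)C[C@H](O)c2ccc(Oc3c(OC)cc4c(c3OC)[C@@H](O)C[C@@H](c3ccc(OCc5ccccc5)cc3)O4)cc2)c(Br)c1 | intermediate
18 | (2S,4S)-2-[4-({(2S,4S)-2-[4-(benzyloxy)phenyl]-4-hydroxy-5,7-dimethoxychroman-6-yl}oxy)phenyl]-5,7-dimethoxychroman-4-ol (both rings 2,4-cis) | COc1cc(OC)c2c(c1)O[C@H](c1ccc(Oc3c(OC)cc4c(c3OC)[C@@H](O)C[C@@H](c3ccc(OCc5ccccc5)cc3)O4)cc1)C[C@@H]2O | intermediate
19 | (2S)-2-[4-({(2S)-2-[4-(benzyloxy)phenyl]-5,7-dimethoxy-4-oxochroman-6-yl}oxy)phenyl]-5,7-dimethoxychroman-4-one | COc1cc(OC)c2c(c1)O[C@H](c1ccc(Oc3c(OC)cc4c(c3OC)C(=O)C[C@@H](c3ccc(OCc5ccccc5)cc3)O4)cc1)CC2=O | intermediate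
20 | tris(dichloroboryl) ether of the target at O5, O5'' and O4''' (not isolated) | COc1cc(OB(Cl)Cl)c2c(c1)O[C@H](c1ccc(Oc3c(OC)cc4c(c3OB(Cl)Cl)C(=O)C[C@@H](c3ccc(OB(Cl)Cl)cc3)O4)cc1)CC2=O | intermediate
21 | 7,7''-di-O-methyltetrahydrohinokiflavone, (2S)-5-hydroxy-2-[4-({(2S)-5-hydroxy-2-(4-hydroxyphenyl)-7-methoxy-4-oxochroman-6-yl}oxy)phenyl]-7-methoxychroman-4-one | COc1cc(O)c2c(c1)O[C@H](c1ccc(Oc3c(OC)cc4c(c3O)C(=O)C[C@@H](c3ccc(O)cc3)O4)cc1)CC2=O | target

**Count**
Total steps: 10. Longest linear sequence: 10 steps (1 or 2 to 21); 6 and 10 enter as side inputs.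

**Steps most likely to fail**

Step 8. What may go wrong is hydride transfer: a benzylic palladium alkoxide undergoes β-hydride elimination, so that a carbinol is oxidized while the aryl bromide is reduced, before C–O reductive elimination can close the ring. The fallback leaves palladium cross-coupling for a copper-mediated Ullmann etherification, a different mechanistic manifold in which the copper alkoxide has no comparable hydride pathway. Tetraol 15 would be heated with CuI (monovalent copper), 3,4,7,8-tetramethyl-1,10-phenanthroline and Cs2CO3 in toluene at 110 °C. The sequence sets out from 15, passes through the same monocyclized bromo diols 16 and 17 and returns to the route at 18; it makes no compound outside the list (F0).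

Step 7. What may go wrong is stalling: the carbonyl groups at C4 and C4'', each flanked by a bromine and a methoxy group, may be reduced too slowly by the ruthenium hydride, so that hydride delivery ends after C2 and C2''. The fallback replaces catalyst control by substrate control for the second pair of reductions. The transfer hydrogenation of 13 would be stopped at the bis(β-hydroxy ketone) 14, which is isolated in this variant. The remaining ketones would then be reduced with Me4NBH(OAc)3 in MeCN/AcOH at −30 °C (Evans–Saksena reduction), the C2 and C2'' hydroxyls binding boron and delivering hydride intramolecularly to give the anti diols. The sequence sets out from 13 and returns at 15; it makes no compound outside the list (F0).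

Step 3. What may go wrong is proton transfer from the acetyl group of 5 to the lithium enolate, which scrambles the enolates and leads to self-condensation of the keto aldehyde. The fallback joins the fragments without any basic enolate, as a Mukaiyama aldol addition. Ketone 6 would be silylated (TMSOTf, Et3N, CH2Cl2, 0 °C) to trimethyl({1-[4-(benzyloxy)phenyl]ethenyl}oxy)silane F1. This adds to the aldehyde of 5 under Sc(OTf)3 catalysis (CH2Cl2, −78 °C) to give the trimethylsilyl ether of the aldol F2. Citric acid in THF/H2O removes the silyl group. The sequence sets out from 6 (with 5) and returns at 8.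

**Further compounds**
F1 | step 3 | trimethyl({1-[4-(benzyloxy)phenyl]ethenyl}oxy)silane | C=C(O[Si](C)(C)C)c1ccc(OCc2ccccc2)cc1
F2 | step 3 | racemic 3-[3-(4-acetylphenoxy)-6-bromo-2,4-dimethoxyphenyl]-1-[4-(benzyloxy)phenyl]-3-(trimethylsilyloxy)propan-1-one | CC(=O)c1ccc(Oc2c(OC)cc(Br)c(C(O[Si](C)(C)C)CC(=O)c3ccc(OCc4ccccc4)cc3)c2OC)cc1
F0 | step 7 | none | none
F0 | step 8 | none | none
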